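**Retrosynthetic overview**

1. The pyran ring is opened at O1–C2 (intramolecular Mitsunobu etherification with inversion, after one global desilylation), leading back to an open-chain phenol that carries an (R)-benzylic carbinol three carbons from C4a.
2. The chroman benzene ring is then taken apart by a cyclobutenone/ynol ether benzannulation: C8a, C6, C5 and C4a come from a 4-alkyl-3-methoxycyclobutenone, C8 and C7 from an (E)-methoxyenyne that already carries ring A; the net new bonds are C8–C8a and C6–C7.
3. The feature used: the chroman benzene ring (C4a, C5, C6, C7, C8, C8a) is a pentasubstituted phloroglucinol with three different oxygens (C5–OMe, C7–OMe, C8a–O1), carbon substituents at C4a and C8, and only O1 needing to be free; the annulation delivers exactly this pattern with the single free hydroxyl at C8a.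
4. The cyclobutenone comes from an aldoketene and methoxyacetylene ([2+2]), its stereocentre from asymmetric transfer hydrogenation; the enyne comes from Negishi coupling of methoxyethynylzinc chloride with the ring A (E)-iodoalkene (Takai olefination of a formylated phenol).
5. Ring order: ring A and the phenyl ring are bought; the chroman benzene ring is formed in the key step; the pyran ring is closed last.

Key step: step 10

**Remarks on the chemistry (assumptions and design choices)**

- 3,5-Dimethoxy-4-methylphenol is taken as a catalogue compound.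
- The 4-alkyl group of the cyclobutenone is installed by ketene–alkyne cycloaddition, not by alkylating a cyclobutenone at C4, because the enolate needed for that would be an antiaromatic cyclobutadienolate. The cyclobutenone is used as the mixture of epimers at its ring carbon, which becomes aromatic C4a.
- The ring A phenol is carried as a TBS ether, so that one fluoride step frees it together with the benzylic alcohol and no acid touches the electron-rich 2-hydroxystilbene at the end.
- Methoxyacetylene (bp about 23 °C) is handled as a cold solution and serves both fragments.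

**Route**

Step 1
Reactants: 1 chloroacetaldehyde dimethyl acetal (2-chloro-1,1-dimethoxyethane)
Product: 3 methoxyacetylene (methoxyethyne; kept as a cold THF solution), via sodium methoxyacetylide 2 (not isolated)
Conditions: NaNH2 (3 equiv), liq. NH3, −33 °C; evaporate NH3; cold sat. aq. NaCl, −20 °C; distil into THF at −78 °C
Reagents that add atoms: none
Why: Amide-induced loss of methanol and then of HCl (two β-eliminations) should give the sodium acetylide, protonated on quench; this is the standard preparation of alkoxyacetylenes, and the methyl ether is chosen because it has no β-hydrogen for retro-ene loss on later heating.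

Step 2
Reactants: 4 methyl 5-oxo-5-phenylpentanoate
Product: 5 methyl (5R)-5-hydroxy-5-phenylpentanoate
Conditions: RuCl(p-cymene)[(R,R)-TsDPEN] (1 mol%), HCO2H/Et3N (5:2), 30 °C
Reagents that add atoms: none
Why: Noyori asymmetric transfer hydrogenation of an aryl alkyl ketone; the (R,R)-TsDPEN ligand directs hydride to the face that gives the (R)-carbinol, the ester is untouched, and the hydroxy ester is silylated without delay to forestall lactonization.

Step 3
Reactants: 5 methyl (5R)-5-hydroxy-5-phenylpentanoate
Product: 6 methyl (5R)-5-(tert-butyldimethylsilyloxy)-5-phenylpentanoate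
Conditions: TBSCl, imidazole, DMF, rt
Reagents that add atoms: tert-butyldimethylsilyl chloride (TBSCl), CC(C)(C)[Si](C)(C)Cl
Why: Standard silylation of a secondary benzylic alcohol at oxygen, which leaves the stereocentre unchanged.

Step 4
Reactants: 6 methyl (5R)-5-(tert-butyldimethylsilyloxy)-5-phenylpentanoate
Product: 7 (5R)-5-(tert-butyldimethylsilyloxy)-5-phenylpentanoic acid
Conditions: LiOH·H2O, THF/MeOH/H2O (3:1:1), rt; then 1 M HCl to pH 4, 0 °C
Reagents that add atoms: lithium hydroxide, [Li+].[OH-]
Why: Ester saponification; the secondary TBS ether should survive hydroxide at room temperature and a brief, cold, mildly acidic work-up.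

Step 5
Reactants: 7 (5R)-5-(tert-butyldimethylsilyloxy)-5-phenylpentanoic acid; 3 methoxyacetylene
Product: 10 4-[(3R)-3-(tert-butyldimethylsilyloxy)-3-phenylpropyl]-3-methoxycyclobut-2-en-1-one (mixture of epimers at ring C4), via acid chloride 8 (not isolated), via aldoketene 9 (not isolated)
Conditions: 1-chloro-N,N,2-trimethylprop-1-en-1-amine (1.1 equiv), CH2Cl2, 0 °C to rt; then slow addition to 3 (3 equiv), Et3N (1.5 equiv), Et2O, 0 °C to rt, sealed flask
Reagents that add atoms: none
Why: The chloroenamine should form the acid chloride under neutral conditions (no HCl reaches the silyl ether), Et3N dehydrochlorinates it to the aldoketene, and this adds to the electron-rich alkyne in a regioselective thermal [2+2] cycloaddition (ketene carbonyl carbon to the unsubstituted alkyne carbon), the known route to 4-alkyl-3-alkoxycyclobutenones; the new ring stereocentre forms unselectively and is erased in step 10.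

Step 6
Reactants: 11 3,5-dimethoxy-4-methylphenol
Product: 13 6-hydroxy-2,4-dimethoxy-3-methylbenzaldehyde, via salicyl alcohol 12 (not isolated)
Conditions: MgCl2 (1.5 equiv), Et3N (3.75 equiv), (CH2O)n (6 equiv), MeCN, reflux; then 1 M HCl
Reagents that add atoms: paraformaldehyde (formaldehyde), C=O
Why: Magnesium-mediated ortho-formylation of a phenol (chelation-directed hydroxymethylation, then hydride transfer to a second formaldehyde); the two ortho positions are equivalent and the para position carries the methyl group, so a single aldehyde is expected.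

Step 7
Reactants: 13 6-hydroxy-2,4-dimethoxy-3-methylbenzaldehyde
Product: 14 6-(tert-butyldimethylsilyloxy)-2,4-dimethoxy-3-methylbenzaldehyde
Conditions: TBSCl, imidazole, DMF, rt
Reagents that add atoms: tert-butyldimethylsilyl chloride (TBSCl), CC(C)(C)[Si](C)(C)Cl
Why: Standard silylation of a phenol; the hydroxyl has only one ortho substituent, so the hydrogen-bonded phenol should still be silylated readily.

Step 8
Reactants: 14 6-(tert-butyldimethylsilyloxy)-2,4-dimethoxy-3-methylbenzaldehyde
Product: 15 tert-butyl{2-[(E)-2-iodoethenyl]-3,5-dimethoxy-4-methylphenoxy}dimethylsilane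
Conditions: CrCl2 (6 equiv), CHI3 (2 equiv), THF/1,4-dioxane (1:6), 0 °C to rt, dark
Reagents that add atoms: iodoform, IC(I)I
Why: Takai olefination; the geminal dichromium species from CHI3 adds to the aldehyde and eliminates to the (E)-iodoalkene, with aromatic aldehydes giving high E selectivity, and aryl silyl and methyl ethers are inert to CrCl2.

Step 9
Reactants: 15 tert-butyl{2-[(E)-2-iodoethenyl]-3,5-dimethoxy-4-methylphenoxy}dimethylsilane; 3 methoxyacetylene
Product: 18 tert-butyl{3,5-dimethoxy-2-[(1E)-4-methoxybut-1-en-3-yn-1-yl]-4-methylphenoxy}dimethylsilane, via lithium methoxyacetylide 16 (not isolated), via methoxyethynylzinc chloride 17 (not isolated)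
Conditions: 3 (1.5 equiv), n-BuLi, THF, −78 °C; ZnCl2 (1.6 equiv), −78 to 0 °C; then 15, Pd(PPh3)4 (5 mol%), THF, rt; chromatography on Et3N-deactivated silica
Reagents that add atoms: none
Why: Negishi coupling of an alkoxyethynylzinc chloride with an alkenyl iodide under zerovalent palladium catalysis, which proceeds with retention of the E geometry; the zinc acetylide is mild enough for the aryl silyl ether.

Step 10
Reactants: 10 4-[(3R)-3-(tert-butyldimethylsilyloxy)-3-phenylpropyl]-3-methoxycyclobut-2-en-1-one; 18 tert-butyl{3,5-dimethoxy-2-[(1E)-4-methoxybut-1-en-3-yn-1-yl]-4-methylphenoxy}dimethylsilane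
Product: 23 2-{(E)-2-[2-(tert-butyldimethylsilyloxy)-4,6-dimethoxy-5-methylphenyl]ethenyl}-6-[(3R)-3-(tert-butyldimethylsilyloxy)-3-phenylpropyl]-3,5-dimethoxyphenol, via vinylketene 19 (not isolated), via vinylcyclobutenone 20 (not isolated), via dienylketene 21 (not isolated), via cyclohexadienone 22 (not isolated)
Conditions: 10 (1.0 equiv), 18 (1.3 equiv), toluene (0.4 M), 80 °C then 110 °C, sealed tube, Ar
Reagents that add atoms: none
Why: Thermal 4π electrocyclic opening of 10 gives vinylketene 19, whose ketene C=C adds to the ynol ether of 18 in a polarised [2+2] cycloaddition (carbonyl carbon to the alkyne carbon β to OMe) to give vinylcyclobutenone 20; a second 4π opening gives dienylketene 21, and 6π electrocyclization followed by tautomerization of dienone 22 gives phenol 23. The closest known reaction type is the Danheiser benzannulation of cyclobutenones with alkoxy- or siloxyalkynes. The chroman benzene ring is closed by the disrotatory 6π electrocyclization, which re-forms the C4a–C8a bond opened at the start, so that the net new bonds are C8–C8a and C6–C7 and the ketene oxygen appears as the free C8a hydroxyl. No stereocentre is created: the ring carbon of 10 becomes aromatic C4a, and the benzylic silyloxy centre is remote and untouched. The step needs regioselectivity in the [2+2] event, secured by the matched polarity of the ketene carbonyl carbon and the methoxy-bearing alkyne, and periselectivity in the electrocyclization, secured by the E alkene, which holds ring A (both ortho positions substituted) away from the ketene carbon. Methyl ynol and enol ethers are used because they cannot lose an alkene by retro-ene fragmentation at this temperature, and the di-ortho-substituted phenol formed should be too hindered to be acylated readily by remaining ketene.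

Step 11
Reactants: 23 2-{(E)-2-[2-(tert-butyldimethylsilyloxy)-4,6-dimethoxy-5-methylphenyl]ethenyl}-6-[(3R)-3-(tert-butyldimethylsilyloxy)-3-phenylpropyl]-3,5-dimethoxyphenol
Product: 24 2-[(E)-2-(2-hydroxy-4,6-dimethoxy-5-methylphenyl)ethenyl]-6-[(3R)-3-hydroxy-3-phenylpropyl]-3,5-dimethoxyphenol
Conditions: TBAF (3 equiv), AcOH (3 equiv), THF, 0 °C to rt, Ar
Reagents that add atoms: none
Why: Fluoride desilylation should cleave both Si–O bonds (aryl ether fast, benzylic ether more slowly); acetic acid buffering protects the electron-rich phenoxides from air oxidation and leaves the stilbene and the stereocentre untouched.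

Step 12
Reactants: 24 2-[(E)-2-(2-hydroxy-4,6-dimethoxy-5-methylphenyl)ethenyl]-6-[(3R)-3-hydroxy-3-phenylpropyl]-3,5-dimethoxyphenol
Product: 26 2-{(E)-2-[(2S)-5,7-dimethoxy-2-phenyl-3,4-dihydro-2H-chromen-8-yl]ethenyl}-3,5-dimethoxy-4-methylphenol (CNP0000264.1), via alkoxyphosphonium zwitterion 25 (not isolated)
Conditions: PPh3 (1.5 equiv), DIAD (1.5 equiv), THF (0.01 M), 0 °C to rt
Reagents that add atoms: none
Why: Intramolecular Mitsunobu etherification; only the secondary benzylic hydroxyl can be activated as the alkoxyphosphonium ion, and the C8a phenoxide displaces it in a 6-exo-tet SN2 closure with inversion, turning the (R)-carbinol into the (2S)-chroman, while the ring A phenol could react only intermolecularly, which high dilution suppresses.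

**Compound list**

1 | chloroacetaldehyde dimethyl acetal (2-chloro-1,1-dimethoxyethane) | COC(CCl)OC | starting material
2 | sodium methoxyacetylide (formed in the flask) | [Na+].[C-]#COC | intermediate
3 | methoxyacetylene (methoxyethyne) | COC#C | intermediate
4 | methyl 5-oxo-5-phenylpentanoate | COC(=O)CCCC(=O)c1ccccc1 | starting material
5 | methyl (5R)-5-hydroxy-5-phenylpentanoate | COC(=O)CCC[C@@H](O)c1ccccc1 | intermediate
6 | methyl (5R)-5-(tert-butyldimethylsilyloxy)-5-phenylpentanoate | COC(=O)CCC[C@@H](O[Si](C)(C)C(C)(C)C)c1ccccc1 | intermediate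
7 | (5R)-5-(tert-butyldimethylsilyloxy)-5-phenylpentanoic acid | OC(=O)CCC[C@@H](O[Si](C)(C)C(C)(C)C)c1ccccc1 | intermediate
8 | (5R)-5-(tert-butyldimethylsilyloxy)-5-phenylpentanoyl chloride (formed in the flask) | ClC(=O)CCC[C@@H](O[Si](C)(C)C(C)(C)C)c1ccccc1 | intermediate
9 | (5R)-5-(tert-butyldimethylsilyloxy)-5-phenylpent-1-en-1-one, the aldoketene (formed in the flask) | O=C=CCC[C@@H](O[Si](C)(C)C(C)(C)C)c1ccccc1 | intermediate
10 | 4-[(3R)-3-(tert-butyldimethylsilyloxy)-3-phenylpropyl]-3-methoxycyclobut-2-en-1-one (both epimers at ring C4) | COC1=CC(=O)C1CC[C@@H](O[Si](C)(C)C(C)(C)C)c1ccccc1 | intermediate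
11 | 3,5-dimethoxy-4-methylphenol | Cc1c(OC)cc(O)cc1OC | starting material
12 | 2-(hydroxymethyl)-3,5-dimethoxy-4-methylphenol (as its magnesium salt in the flask) | COc1cc(O)c(CO)c(OC)c1C | intermediate
13 | 6-hydroxy-2,4-dimethoxy-3-methylbenzaldehyde | COc1cc(O)c(C=O)c(OC)c1C | intermediate
14 | 6-(tert-butyldimethylsilyloxy)-2,4-dimethoxy-3-methylbenzaldehyde | COc1cc(O[Si](C)(C)C(C)(C)C)c(C=O)c(OC)c1C | intermediate
15 | tert-butyl{2-[(E)-2-iodoethenyl]-3,5-dimethoxy-4-methylphenoxy}dimethylsilane | COc1cc(O[Si](C)(C)C(C)(C)C)c(/C=C/I)c(OC)c1C | intermediate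
16 | lithium methoxyacetylide (formed in the flask) | [Li]C#COC | intermediate
17 | methoxyethynylzinc chloride (formed in the flask) | Cl[Zn]C#COC | intermediate
18 | tert-butyl{3,5-dimethoxy-2-[(1E)-4-methoxybut-1-en-3-yn-1-yl]-4-methylphenoxy}dimethylsilane | COc1cc(O[Si](C)(C)C(C)(C)C)c(/C=C/C#COC)c(OC)c1C | intermediate
19 | (7R)-7-(tert-butyldimethylsilyloxy)-3-methoxy-7-phenylhepta-1,3-dien-1-one, the vinylketene (formed in the flask) | COC(=CCC[C@@H](O[Si](C)(C)C(C)(C)C)c1ccccc1)C=C=O | intermediate
20 | [2+2] adduct: 3-methoxy-2-[(E)-2-arylethenyl]-4-(1-methoxyalkenyl)cyclobut-2-en-1-one, aryl being the silylated ring A (formed in the flask; ring carbon unspecified) | COc1cc(O[Si](C)(C)C(C)(C)C)c(/C=C/C2=C(OC)C(C(OC)=CCC[C@@H](O[Si](C)(C)C(C)(C)C)c3ccccc3)C2=O)c(OC)c1C | intermediate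
21 | dienylketene from ring opening of 20 (formed in the flask; reacts through the geometry that brings the chain terminus to the ketene carbon) | COc1cc(O[Si](C)(C)C(C)(C)C)c(/C=C/C(=C=O)C(OC)=CC(OC)=CCC[C@@H](O[Si](C)(C)C(C)(C)C)c2ccccc2)c(OC)c1C | intermediate
22 | 3,5-dimethoxy-2-[(E)-2-arylethenyl]-6-[(3R)-3-(tert-butyldimethylsilyloxy)-3-phenylpropyl]cyclohexa-2,4-dien-1-one (formed in the flask; ring C6 unspecified) | COc1cc(O[Si](C)(C)C(C)(C)C)c(/C=C/C2=C(OC)C=C(OC)C(CC[C@@H](O[Si](C)(C)C(C)(C)C)c3ccccc3)C2=O)c(OC)c1C | intermediate
23 | 2-{(E)-2-[2-(tert-butyldimethylsilyloxy)-4,6-dimethoxy-5-methylphenyl]ethenyl}-6-[(3R)-3-(tert-butyldimethylsilyloxy)-3-phenylpropyl]-3,5-dimethoxyphenol | COc1cc(O[Si](C)(C)C(C)(C)C)c(/C=C/c2c(OC)cc(OC)c(CC[C@@H](O[Si](C)(C)C(C)(C)C)c3ccccc3)c2O)c(OC)c1C | intermediate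
24 | 2-[(E)-2-(2-hydroxy-4,6-dimethoxy-5-methylphenyl)ethenyl]-6-[(3R)-3-hydroxy-3-phenylpropyl]-3,5-dimethoxyphenol | COc1cc(O)c(/C=C/c2c(OC)cc(OC)c(CC[C@@H](O)c3ccccc3)c2O)c(OC)c1C | intermediate
25 | alkoxytriphenylphosphonium C8a-phenoxide zwitterion of 24 (formed in the flask; benzylic centre still R) | COc1cc(O)c(/C=C/c2c(OC)cc(OC)c(CC[C@@H](O[P+](c3ccccc3)(c3ccccc3)c3ccccc3)c3ccccc3)c2[O-])c(OC)c1C | intermediate
26 | 2-{(E)-2-[(2S)-5,7-dimethoxy-2-phenyl-3,4-dihydro-2H-chromen-8-yl]ethenyl}-3,5-dimethoxy-4-methylphenol (CNP0000264.1) | COc1cc(O)c(/C=C/c2c(OC)cc(OC)c3c2O[C@H](c2ccccc2)CC3)c(OC)c1C | target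

**Totals**

Total step count: 12.
Longest linear sequence: 7 steps (steps 2, 3, 4, 5, 10, 11, 12; the ring A arm, steps 6, 7, 8, 9, 10, 11, 12, is equally long).

**Steps most likely to fail**

Step 10 (benzannulation). The vinylogous-ester cyclobutenone may open only at temperatures at which the conjugated enynyl ether is consumed by oligomerization or by side reactions of its styryl unit, so that interception of the vinylketene falls behind ketene dimerization. The fallback separates ring construction from stilbene construction; it sets out from cyclobutenone 10 and methoxyacetylene 3 and comes back at 23. Heating 10 with a large excess of 3 (toluene, sealed tube) should give, by the same annulation with a small unhindered ynol ether, 2-[(3R)-3-(tert-butyldimethylsilyloxy)-3-phenylpropyl]-3,5-dimethoxyphenol F1, in which C8 carries hydrogen. Magnesium-mediated ortho-formylation (MgCl2, Et3N, paraformaldehyde) would then place the aldehyde at the only free position ortho to the hydroxyl, giving 3-[(3R)-3-(tert-butyldimethylsilyloxy)-3-phenylpropyl]-2-hydroxy-4,6-dimethoxybenzaldehyde F2. In parallel, ring A aldehyde 14 would be reduced with NaBH4 to [6-(tert-butyldimethylsilyloxy)-2,4-dimethoxy-3-methylphenyl]methanol F3 and converted with PPh3·HBr into {[6-(tert-butyldimethylsilyloxy)-2,4-dimethoxy-3-methylphenyl]methyl}triphenylphosphonium bromide F4. Wittig reaction of the ylide from F4 (KOtBu in excess, to allow for the free phenol) with F2, followed by thiyl-radical equilibration of the alkene (catalytic PhSSPh, light) to the E isomer, should give 23.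

Step 5 (aldoketene cycloaddition). The aldoketene may dimerize, or the low-boiling alkyne may escape from the mixture, before the cycloaddition takes place. The fallback installs the methyl enol ether by exchange instead of by direct cycloaddition; it sets out from acid 7 (through 8 and 9 as before) and comes back at 10. The ketene would be trapped with commercial ethoxyacetylene (bp 50 °C, usable in large excess as co-solvent) to give 4-[(3R)-3-(tert-butyldimethylsilyloxy)-3-phenylpropyl]-3-ethoxycyclobut-2-en-1-one F5. Acid-catalysed vinylogous transetherification (MeOH, HC(OMe)3, catalytic PPTS, rt) should then give 10. A 1,3-transposition during the exchange is harmless, because the alkyl-bearing ring carbon is adjacent to both oxygenated carbons.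

Step 9 (Negishi coupling). Transmetalation may be incomplete, the zinc acetylide may be protonated, or the ynol ether may be hydrated during coupling and isolation, while the hindered electron-rich iodoalkene is lost by deiodination. The fallback builds the alkynyl ether by elimination instead of cross-coupling; it sets out from aldehyde 14 (bypassing 15) and comes back at 18. Horner–Wadsworth–Emmons olefination of 14 with dimethyl (3-methoxy-2-oxopropyl)phosphonate (LiCl, DBU, MeCN) should give (3E)-4-[6-(tert-butyldimethylsilyloxy)-2,4-dimethoxy-3-methylphenyl]-1-methoxybut-3-en-2-one F6. Enolization toward the methoxymethylene group (KHMDS, PhNTf2, THF, −78 °C) would give (3E)-4-[6-(tert-butyldimethylsilyloxy)-2,4-dimethoxy-3-methylphenyl]-1-methoxybuta-1,3-dien-2-yl trifluoromethanesulfonate F7. Elimination of triflic acid with KOtBu at −78 °C, the established conversion of α-alkoxy ketone enol triflates into alkynyl ethers, should give 18.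

**Further compounds**

F1 | step 10 | 2-[(3R)-3-(tert-butyldimethylsilyloxy)-3-phenylpropyl]-3,5-dimethoxyphenol | COc1cc(OC)c(CC[C@@H](O[Si](C)(C)C(C)(C)C)c2ccccc2)c(O)c1
F2 | step 10 | 3-[(3R)-3-(tert-butyldimethylsilyloxy)-3-phenylpropyl]-2-hydroxy-4,6-dimethoxybenzaldehyde | O=Cc1c(OC)cc(OC)c(CC[C@@H](O[Si](C)(C)C(C)(C)C)c2ccccc2)c1O
F3 | step 10 | [6-(tert-butyldimethylsilyloxy)-2,4-dimethoxy-3-methylphenyl]methanol | COc1cc(O[Si](C)(C)C(C)(C)C)c(CO)c(OC)c1C
F4 | step 10 | {[6-(tert-butyldimethylsilyloxy)-2,4-dimethoxy-3-methylphenyl]methyl}triphenylphosphonium bromide | COc1cc(O[Si](C)(C)C(C)(C)C)c(C[P+](c2ccccc2)(c2ccccc2)c2ccccc2)c(OC)c1C.[Br-]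
F5 | step 5 | 4-[(3R)-3-(tert-butyldimethylsilyloxy)-3-phenylpropyl]-3-ethoxycyclobut-2-en-1-one (both epimers at ring C4) | CCOC1=CC(=O)C1CC[C@@H](O[Si](C)(C)C(C)(C)C)c1ccccc1
F6 | step 9 | (3E)-4-[6-(tert-butyldimethylsilyloxy)-2,4-dimethoxy-3-methylphenyl]-1-methoxybut-3-en-2-one | COCC(=O)/C=C/c1c(O[Si](C)(C)C(C)(C)C)cc(OC)c(C)c1OC
F7 | step 9 | (3E)-4-[6-(tert-butyldimethylsilyloxy)-2,4-dimethoxy-3-methylphenyl]-1-methoxybuta-1,3-dien-2-yl trifluoromethanesulfonate (either geometry at the enol ether) | COC=C(OS(=O)(=O)C(F)(F)F)/C=C/c1c(O[Si](C)(C)C(C)(C)C)cc(OC)c(C)c1OC
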